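## Analysis of the target

Numbering used throughout: chromanone part (rings A/C) O1, C2, C3, C4(=O), C4a, C5–C8, C8a; chroman part (arene B fused to pyran D) O1', C2'(Me)2, C3'(OH), C4'H2, C4a', C5', C6', C7', C8'(OH), C8a'. C2 is bonded to C6'.

- Target 14 is a (2S)-7-hydroxyflavanone whose B ring is the arene of a (3'S)-3',8'-dihydroxy-2',2'-dimethylchromane. The two bicycles are held together by the single bond C2–C6'.
- There are only two stereocentres, C2 (S) and C3' (S). They lie on opposite sides of the B-ring arene, so neither can steer the other; each needs reagent control, and C2 epimers differing only at a remote centre are expected to be hard to separate.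
- C2 is the fragile centre: benzylic, oxygen-bearing and β to the C4 carbonyl. Base opens ring C by retro-oxa-Michael reaction to the 2'-hydroxychalcone and scrambles it, so C2 should be made late and see only mild acid afterwards.
- C3' is a secondary carbinol next to the quaternary C2' of a tertiary alkyl aryl ether. Strong Lewis acids (as needed to cleave aryl methyl ethers) would open ring D, which limits the protecting groups.
- O1' and O8' form an oxidation-prone catechol that must be differentiated (one ring ether, one free phenol). O7 is a vinylogous acid.
- The feature the route exploits: the B-ring arene is 1,2,3-trisubstituted (C4a', C8a', C8'). In a precursor with C6'–H, that hydrogen is the only aromatic C–H without an ortho substituent, and C6' is exactly the carbon that carries C2.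
- The bond C2–C6' can therefore be made from a C–H bond, and because C2 is one end of it, the labile stereocentre can be created in the same event that joins the two halves.

## Retrosynthetic reasoning

**14 ⇐ 13.** The two acetal C–O bonds at O7 and O8' are cut. Methoxymethyl ethers are chosen because dilute acid removes them and C2 tolerates acid. They carry no aryl C–H (a benzyl ether would itself be borylated in the key step) and need no Lewis acid (a methyl ether would). The forward step must free two phenols without touching C2, ring D or C3'–OH.

**13 ⇐ 8 + 10 (with 11).** The bond C2–C6' is cut. It is the most convergent cut, dividing 13 into two bicycles of similar size. It also avoids the O1–C2 bond, whose formation is reversible and whose reverse is the racemisation pathway. The precursors are much simpler than the product: 10 is flat and achiral, 8 carries only C3'. In the forward direction C6'–H of 8 is converted with diboron 11 into the C6'–B bond of 12, and a chiral rhodium aryl then adds to the Re face of C2=C3 of 10. This one operation has to deliver site selectivity on ring B, the C–C bond and the C2 configuration.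

**10 ⇐ 9.** The O7–acetal bond is cut. The free vinylogous acid of 9 would be deprotonated under the coupling conditions and deactivate the enone, so it is masked in one step.

**8 ⇐ 7 ⇐ 6.** First the C4'–H bond is cut (back to the benzylic C4'–O bond of epoxide 7), then both epoxide C–O bonds (back to olefin 6). C3' sits next to a quaternary carbon and is a poor site for direct asymmetric oxygenation. The C3'=C4' bond of 6, however, is a cis-disubstituted, aryl-conjugated olefin flanked by a gem-dimethyl group, the substrate class best suited to manganese–salen epoxidation. Hydrogenolysis then has to break only the benzylic C4'–O bond, so that the C3'–O bond and its configuration pass unchanged into 8.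

**6 ⇐ 4 ⇐ 2 + 3 ⇐ 1.** Ring D is opened at C4a'–C4' (aromatic propargyl Claisen rearrangement via 5), then the O1'–C2' ether bond is cut, then the O8' acetal. One ortho position of 4 carries O8', so the rearrangement can only go to C4a'. This delivers the complete carbon skeleton and oxygen pattern of ring B/D from catechol 1 and the C5 chloride 3.

## Alternatives that were turned down

**Alternative 1:** the textbook route.
- Disconnection: O1–C2 and C2=C3. Claisen–Schmidt condensation of aldehyde A1 with acetophenone A2 gives 2'-hydroxychalcone A3.
- Forward key step: 6-endo-trig intramolecular oxa-Michael addition of A3 to 13.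
- Why turned down: the cyclisation of a chalcone without a second activating group at C3 is reversible and only weakly downhill. Any basic or hydrogen-bonding catalyst works under conditions in which the product reopens, so enantiocontrol rests on the very equilibrium that racemises C2; the remote C3' gives no bias. A1 also needs an extra carbon at C6', to be installed by formylation or carried as an aldehyde through the hypochlorite epoxidation. More steps, with the stereocentre on its weakest footing.

**Alternative 2:** asymmetric reduction of a flavone.
- Disconnection: the C2–H and C3–H bonds; flat flavone A4 is built first.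
- Forward key step: enantioselective hydrogenation (or conjugate reduction) of C2=C3 of A4 to 13.
- Why turned down: A4 needs the same C–C construction as any other route plus an oxidation-level adjustment. Its C2=C3 bond is a vinylogous ester conjugated to two electron-rich arenes, hence a poor hydrogenation substrate. Over-reduction at C4 is expected, and re-oxidation could not distinguish C4–OH from C3'–OH, forcing an extra protecting group on C3'.

**Alternative 3:** ring D closed last (the biomimetic order).
- Disconnection: the O1'–C2' bond. Prenylated flavanone A5 is epoxidised to A6.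
- Forward key step: asymmetric ketone-catalysed epoxidation of A5, then selective unmasking of the ring oxygen and acid-mediated 6-endo epoxide opening.
- Why turned down: the epoxidation runs with persulfate at pH about 10, which endangers both C2 (retro-oxa-Michael) and the C4 ketone (Baeyer–Villiger). One of three identical acetals would have to be removed selectively. The 6-endo/5-exo competition at the trisubstituted epoxide is decided by acid strength, and the acid needed for 6-endo also promotes hydride-shift rearrangement. All of this would be played out on the most advanced intermediate.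

Key step: step 7

Assumption: the (S,S)-diene–rhodium catalyst is taken to arylate the Re face of C2 of 10 (the sense that gives (S)-3-arylcyclohexanones from cyclohexenone). If a model run with a simple aryl boronate shows the opposite sense, the (R,R)-ligand is used in step 7 with nothing else changed.

## Route

Step 1
Reactants: 1 catechol
Product: 2 2-(methoxymethoxy)phenol
Conditions: 1 (3 equiv), NaH (1.0 equiv), MOMCl (1.0 equiv), DMF, 0 °C to rt
Reagents that add atoms: chloromethyl methyl ether, COCCl
Why: O-alkylation of the monophenoxide (Williamson-type acetal formation); the excess of cheap 1 should hold bis-alkylation down and is removed by aqueous washing.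

Step 2
Reactants: 2 2-(methoxymethoxy)phenol; 3 3-chloro-3-methylbut-1-yne
Product: 4 1-(methoxymethoxy)-2-[(2-methylbut-3-yn-2-yl)oxy]benzene
Conditions: CuCl2·2H2O (1 mol%), DBU (1.3 equiv), MeCN, 0 °C
Reagents that add atoms: none
Why: Copper-catalysed propargylic etherification of a phenol with a tertiary propargylic chloride (copper acetylide/allenylidene pathway), which forms hindered aryl 1,1-dimethylpropargyl ethers where SN2 cannot.

Step 3
Reactants: 4 1-(methoxymethoxy)-2-[(2-methylbut-3-yn-2-yl)oxy]benzene
Product: 6 8-(methoxymethoxy)-2,2-dimethyl-2H-chromene, via ortho-allenylphenol 5 (not isolated)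
Conditions: PhNEt2, 185 °C, sealed tube
Reagents that add atoms: none
Why: Aromatic propargyl Claisen rearrangement: [3,3] shift to the only free ortho carbon and tautomerisation to 5, then 1,5-hydrogen shift and oxa-6π electrocyclisation close ring D; the basic solvent protects the acetal.

Step 4
Reactants: 6 8-(methoxymethoxy)-2,2-dimethyl-2H-chromene
Product: 7 (3S,4S)-3,4-epoxy-8-(methoxymethoxy)-2,2-dimethylchromane
Conditions: (S,S)-Mn(salen)Cl (Jacobsen catalyst, 3 mol%), 4-phenylpyridine N-oxide (15 mol%), aq NaOCl (pH 11.3), CH2Cl2, 0 °C
Reagents that add atoms: sodium hypochlorite, [Na+].[O-]Cl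
Why: Jacobsen–Katsuki epoxidation of a cis-disubstituted aryl-conjugated olefin; 2,2-dimethylchromenes are the model substrate class, and the (S,S)-catalyst is expected to deliver oxygen to the face that gives the (3S,4S)-epoxide, which fixes C3' by catalyst control.

Step 5
Reactants: 7 (3S,4S)-3,4-epoxy-8-(methoxymethoxy)-2,2-dimethylchromane
Product: 8 (3S)-8-(methoxymethoxy)-2,2-dimethylchroman-3-ol
Conditions: H2 (1 atm), 10% Pd/C, Et3N (5 mol%), EtOAc, rt
Reagents that add atoms: none
Why: Hydrogenolysis of the benzylic C4'–O bond of an aryl epoxide; the C3'–O bond is not touched, so the (S) configuration is carried over, and the trace of amine suppresses acid-induced rearrangement on the support.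

Step 6
Reactants: 9 7-hydroxy-4H-chromen-4-one
Product: 10 7-(methoxymethoxy)-4H-chromen-4-one
Conditions: MOMCl (1.3 equiv), iPr2NEt (1.5 equiv), CH2Cl2, 0 °C to rt
Reagents that add atoms: chloromethyl methyl ether, COCCl
Why: O-alkylation of the acidic 7-hydroxyl group (a vinylogous carboxylic acid), which is fully ionised by the amine base.

Step 7
Reactants: 8 (3S)-8-(methoxymethoxy)-2,2-dimethylchroman-3-ol; 10 7-(methoxymethoxy)-4H-chromen-4-one; 11 bis(pinacolato)diboron
Product: 13 (2S)-2-[(3S)-3-hydroxy-8-(methoxymethoxy)-2,2-dimethylchroman-6-yl]-7-(methoxymethoxy)chroman-4-one, via bis-boronate 12 (not isolated)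
Conditions: (i) 8 (1.3 equiv), 11 (1.1 equiv per 8), [Ir(OMe)(cod)]2 (1.5 mol%), dtbpy (3 mol%), THF, 80 °C, then evaporation; (ii) 10 (1.0 equiv), [RhCl((S,S)-Ph-bod*)]2 (3 mol% Rh), KOH (0.3 equiv), degassed toluene/H2O 10:1, 40 °C
Reagents that add atoms: none
Why: Stage (i) is a sterically governed iridium-catalysed arene C–H borylation: the Ir(III) tris(boryl)/dtbpy complex activates only C6'–H, the one aromatic C–H of 8 without an ortho substituent (C5'–H is blocked by C4', C7'–H by the O8' acetal), while C3'–OH is capped in situ as its O–Bpin ester, so that 8 and 11 give 12 and H2. Stage (ii) is a rhodium-catalysed asymmetric 1,4-addition of the aryl boronate to the chromone: hydroxide-assisted boron-to-rhodium transmetalation, carborhodation of C2=C3 of 10, and hydrolysis of the oxa-π-allyl rhodium enolate, which also cleaves the O–Bpin ester. The closest known reaction type is the one-pot arene C–H borylation/rhodium 1,4-addition sequence on simple enones, combined with the rhodium–chiral diene arylation of chromones by arylboronic acids. No ring is closed; the step forms the C2–C6' bond that joins the two bicycles. The new stereocentre C2 is set by the chiral diene on rhodium, which exposes the Re face of C2 to the migrating aryl group; C3' is too remote to influence it, so there is no mismatched case. The selectivities needed are site selectivity in the borylation, secured by the 1,2,3-substitution pattern of ring B, and 1,4- over 1,2-addition without opening of ring C, secured by the diene–rhodium catalyst, the sub-stoichiometric base and the two-phase medium at 40 °C. Protodeboronation of 12 only returns 8, which can be recovered.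

Step 8
Reactants: 13 (2S)-2-[(3S)-3-hydroxy-8-(methoxymethoxy)-2,2-dimethylchroman-6-yl]-7-(methoxymethoxy)chroman-4-one
Product: 14 (2S)-2-[(3S)-3,8-dihydroxy-2,2-dimethylchroman-6-yl]-7-hydroxychroman-4-one
Conditions: 3 M aq HCl, MeOH, 45 °C
Reagents that add atoms: none
Why: Acid-catalysed acetal exchange frees both phenols; C2 cannot epimerise without a phenoxide/enolate, and the tertiary aryl ether and the secondary carbinol should be stable to dilute acid in methanol, which also traps the formaldehyde equivalent.

## Compound list

1 | catechol | Oc1ccccc1O | starting material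
2 | 2-(methoxymethoxy)phenol | COCOc1ccccc1O | intermediate
3 | 3-chloro-3-methylbut-1-yne | CC(C)(Cl)C#C | starting material
4 | 1-(methoxymethoxy)-2-[(2-methylbut-3-yn-2-yl)oxy]benzene | COCOc1ccccc1OC(C)(C)C#C | intermediate
5 | 2-(methoxymethoxy)-6-(3-methylbuta-1,2-dien-1-yl)phenol | COCOc1cccc(C=C=C(C)C)c1O | intermediate
6 | 8-(methoxymethoxy)-2,2-dimethyl-2H-chromene | COCOc1cccc2C=CC(C)(C)Oc12 | intermediate
7 | (3S,4S)-3,4-epoxy-8-(methoxymethoxy)-2,2-dimethylchromane | CC1(C)Oc2c(OCOC)cccc2[C@@H]3O[C@H]13 | intermediate
8 | (3S)-8-(methoxymethoxy)-2,2-dimethylchroman-3-ol | CC1(C)Oc2c(OCOC)cccc2C[C@@H]1O | intermediate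
9 | 7-hydroxy-4H-chromen-4-one | O=c1ccoc2cc(O)ccc12 | starting material
10 | 7-(methoxymethoxy)-4H-chromen-4-one | O=c1ccoc2cc(OCOC)ccc12 | intermediate
11 | bis(pinacolato)diboron | CC1(C)OB(OC1(C)C)B1OC(C)(C)C(C)(C)O1 | starting material
12 | 2-{[(3S)-8-(methoxymethoxy)-2,2-dimethyl-6-(4,4,5,5-tetramethyl-1,3,2-dioxaborolan-2-yl)chroman-3-yl]oxy}-4,4,5,5-tetramethyl-1,3,2-dioxaborolane | CC1(C)Oc2c(OCOC)cc(B3OC(C)(C)C(C)(C)O3)cc2C[C@@H]1OB1OC(C)(C)C(C)(C)O1 | intermediate
13 | (2S)-2-[(3S)-3-hydroxy-8-(methoxymethoxy)-2,2-dimethylchroman-6-yl]-7-(methoxymethoxy)chroman-4-one | CC1(C)Oc2c(OCOC)cc([C@@H]3CC(=O)c4ccc(OCOC)cc4O3)cc2C[C@@H]1O | intermediate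
14 | (2S)-2-[(3S)-3,8-dihydroxy-2,2-dimethylchroman-6-yl]-7-hydroxychroman-4-one | CC1(C)Oc2c(O)cc([C@@H]3CC(=O)c4ccc(O)cc4O3)cc2C[C@@H]1O | target

## Step count and risk

Total steps: 8. Longest linear sequence: 7 (steps 1–5, 7, 8); the chromone branch is one step (step 6).

**Step 7 (key step).**
- What may go wrong: slow transfer of the aryl group from the pinacol ester to rhodium in the presence of iridium residues, together with the reduced electrophilicity of a 7-alkoxychromone, so that protodeboronation outruns addition. Base-mediated retro-oxa-Michael opening of the product may also erode the configuration at C2.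
- Fallback: this sets out from 8 and gives up both the one-pot and the basic rhodium manifold. The borylation is run alone with 11 and worked up with methanol to give (3S)-8-(methoxymethoxy)-2,2-dimethyl-6-(4,4,5,5-tetramethyl-1,3,2-dioxaborolan-2-yl)chroman-3-ol F1. Periodate cleavage (NaIO4, NH4OAc, acetone/H2O) gives [(3S)-3-hydroxy-8-(methoxymethoxy)-2,2-dimethylchroman-6-yl]boronic acid F2. F2 is added to 10 by cationic palladium(II) catalysis (Pd(OCOCF3)2, (R)-t-BuPyOx, NH4PF6, H2O, ClCH2CH2Cl, 60 °C; ligand antipode fixed by the same model run as in the assumption). This proceeds by carbopalladation and protonolysis under weakly acidic conditions, in which ring C cannot open by an E1cB path. It comes back to the route at 13.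

**Step 4.**
- What may go wrong: insufficient facial discrimination, because the O8' substituent next to the ring oxygen may perturb the approach of the olefin to the manganese oxo species; and acid-triggered opening of the electron-rich benzylic epoxide during isolation.
- Fallback: this sets out from 6 and moves the stereo-defining event from the olefin to a ketone. Dimethyldioxirane (acetone, 0 °C) gives racemic 3,4-epoxy-8-(methoxymethoxy)-2,2-dimethylchromane F3. Catalytic ZnI2 in toluene induces the Meinwald rearrangement (benzylic C–O ionisation, 1,2-hydride shift) to 8-(methoxymethoxy)-2,2-dimethylchroman-3-one F4. Corey–Bakshi–Shibata reduction ((R)-Me-CBS, BH3·SMe2, THF, −20 °C), with the quaternary C2' as the large and C4'H2 as the small substituent, should give the (S)-alcohol. It comes back to the route at 8 and bypasses step 5.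

**Step 5.**
- What may go wrong: isomerisation of the epoxide to carbonyl compounds on the carbon support, in competition with C4'–O hydrogenolysis.
- Fallback: this sets out from 7 and replaces heterogeneous hydrogenolysis by an ionic opening followed by a radical reduction. LiBr/AcOH in THF opens the epoxide at the benzylic carbon to (3R,4R)-4-bromo-8-(methoxymethoxy)-2,2-dimethylchroman-3-ol F5. Bu3SnH/AIBN (toluene, 80 °C) removes the bromine through the benzylic radical; the C3'–O bond is never involved. It comes back to the route at 8.

**Step 3.**
- What may go wrong: thermal fragmentation of the tertiary propargylic ether (loss of the C5 unit with return to 2) or loss of the acetal at 185 °C, in competition with the [3,3] shift.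
- Fallback: this sets out from 2 and builds ring D by a condensation instead of a sigmatropic shift. Magnesium-mediated ortho-formylation (MgCl2, Et3N, paraformaldehyde, MeCN, reflux) at the only free ortho position gives 2-hydroxy-3-(methoxymethoxy)benzaldehyde F6. An amine-promoted Petasis-type condensation with (2-methylprop-1-en-1-yl)boronic acid (Bn2NH, dioxane, 90 °C) follows; loss of the amine to an ortho-quinone methide and oxa-6π electrocyclisation close the ring. It comes back to the route at 6 and bypasses steps 2 and 3.

## Further compounds

F1 | step 7 | (3S)-8-(methoxymethoxy)-2,2-dimethyl-6-(4,4,5,5-tetramethyl-1,3,2-dioxaborolan-2-yl)chroman-3-ol | CC1(C)Oc2c(OCOC)cc(B3OC(C)(C)C(C)(C)O3)cc2C[C@@H]1O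
F2 | step 7 | [(3S)-3-hydroxy-8-(methoxymethoxy)-2,2-dimethylchroman-6-yl]boronic acid | CC1(C)Oc2c(OCOC)cc(B(O)O)cc2C[C@@H]1O
F3 | step 4 | racemic 3,4-epoxy-8-(methoxymethoxy)-2,2-dimethylchromane | CC1(C)Oc2c(OCOC)cccc2C3OC13
F4 | step 4 | 8-(methoxymethoxy)-2,2-dimethylchroman-3-one | CC1(C)Oc2c(OCOC)cccc2CC1=O
F5 | step 5 | (3R,4R)-4-bromo-8-(methoxymethoxy)-2,2-dimethylchroman-3-ol | CC1(C)Oc2c(OCOC)cccc2[C@@H](Br)[C@@H]1O
F6 | step 3 | 2-hydroxy-3-(methoxymethoxy)benzaldehyde | COCOc1cccc(C=O)c1O
A1 | alternative 1 | (3S)-3-hydroxy-8-(methoxymethoxy)-2,2-dimethylchromane-6-carbaldehyde | CC1(C)Oc2c(OCOC)cc(C=O)cc2C[C@@H]1O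
A2 | alternative 1 | 1-[2-hydroxy-4-(methoxymethoxy)phenyl]ethan-1-one | CC(=O)c1ccc(OCOC)cc1O
A3 | alternative 1 | (E)-1-[2-hydroxy-4-(methoxymethoxy)phenyl]-3-[(3S)-3-hydroxy-8-(methoxymethoxy)-2,2-dimethylchroman-6-yl]prop-2-en-1-one | CC1(C)Oc2c(OCOC)cc(/C=C/C(=O)c3ccc(OCOC)cc3O)cc2C[C@@H]1O
A4 | alternative 2 | 2-[(3S)-3-hydroxy-8-(methoxymethoxy)-2,2-dimethylchroman-6-yl]-7-(methoxymethoxy)-4H-chromen-4-one | CC1(C)Oc2c(OCOC)cc(-c3cc(=O)c4ccc(OCOC)cc4o3)cc2C[C@@H]1O
A5 | alternative 3 | (2S)-2-[3,4-bis(methoxymethoxy)-5-(3-methylbut-2-en-1-yl)phenyl]-7-(methoxymethoxy)chroman-4-one | CC(C)=CCc1cc([C@@H]2CC(=O)c3ccc(OCOC)cc3O2)cc(OCOC)c1OCOC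
A6 | alternative 3 | (2S)-2-[3-{[(2S)-3,3-dimethyloxiran-2-yl]methyl}-4,5-bis(methoxymethoxy)phenyl]-7-(methoxymethoxy)chroman-4-one | CC1(C)O[C@H]1Cc1cc([C@@H]2CC(=O)c3ccc(OCOC)cc3O2)cc(OCOC)c1OCOC
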